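Two questions stand on each of two flasks: which complex holds most of the charge at the end, and how much it holds.

    complex with one exchanged + incoming ligand ⇌ leaving ligand + complex with two exchanged (K1 = 2.0, k1 = 5.4 M⁻¹ s⁻¹)
    starting complex + complex with one exchanged → side product (k2 = 0.052 M⁻¹ s⁻¹)
    protic impurity + starting complex → quenched substrate (k3 = 0.66 M⁻¹ s⁻¹)
    starting complex + incoming ligand ⇌ leaving ligand + complex with one exchanged (K4 = 0.45, k4 = 1.7 M⁻¹ s⁻¹)
    complex with two exchanged + incoming ligand ⇌ leaving ligand + complex with three exchanged (K5 = 1.4, k5 = 1.3 M⁻¹ s⁻¹)

- midnight: starting complex 0.050 M; incoming ligand 0.150 M; protic impurity 5.00 mM; time 2.0 min
- dusk: starting complex 0.050 M; incoming ligand 0.0500 M; protic impurity 5.00 mM; time 2.0 min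

- which of these there is most of at the end, counted by the starting complex in it, midnight (starting complex / complex with two exchanged / complex with three exchanged / complex with one exchanged)
- which of these there is most of at the end, counted by the starting complex in it, dusk (starting complex / complex with two exchanged / complex with three exchanged / complex with one exchanged)
- amount of the one of these that there is most of at the end, in percent of the starting complex charged, midnight
- amount of the one of these that there is most of at the end, in percent of the starting complex charged, dusk

- in percentages every species weighs as the starting complex in it: one side product counts as two
- run time (midnight): 2.0 min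

Step 5 at dusk has a forward half-life of 0.18 min with the ligand as charged, far shorter than the run of 2.0 min, so this reckoning takes the exchanges as at equilibrium and asks what they leave free. Each complex then stands to the one before it as its constant times ρ = [incoming ligand]/[leaving ligand]. The product of the exchange constants is 1.26, so [complex with three exchanged]/[starting complex] is the cube of ρ/ρc. Here ρc, the crossover ratio, is the free-ligand ratio at which those two complexes stand equal: 0.926.

Take the exchanges first, with trial ratios of 1.00 for midnight and 0.500 for dusk. The weights of the complexes sum to 3.61 and 1.61. Complex with three exchanged then holds 34.9 % at midnight, and starting complex holds 62.2 % at dusk. The mean exchange per complex is 1.67 and 0.714. With the full charge of complex, the ligand balance returns ρ of 0.796 and 0.401.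

Now add the impurity. Reckoned pseudo-first-order against the starting complex that the exchanges hold at the trial ratio, it comes to 3.33 mM of complex taken at midnight and 4.57 mM at dusk.

Then add the side product, each of which takes two complexes: 1.08 mM and 2.72 mM. That leaves 0.0456 M and 0.0427 M of complex. Each side product keeps the one exchange of its complex with one exchanged, so the balance, with that counted, now returns ρ of 0.956 at midnight and 0.570 at dusk, and this reckoning keeps the trials as they stand.

The midnight trial lies above ρc and the dusk trial below it. Midnight: complex with three exchanged, at 31.8 %. Dusk: starting complex, at 53.1 %.

The forecast names complex with three exchanged at 31 % for midnight and starting complex at 52 % for dusk, on the ground that “All the exchange steps relax within seconds to tens of seconds”.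

The simulation gives complex with three exchanged at 31.1 % for midnight and starting complex at 52.8 % for dusk. At the end of midnight, ρ reads 0.985, whose cube against ρc is 1.20, and the two complexes stand at 1.21 to one. The midnight flask with 0.38 M of incoming ligand ends at ρ of 2.12, whose cube against ρc is 12.0, and it holds 64.9 % of complex with three exchanged against 5.38 % of starting complex.

(The numbers are made up; what happens was integrated by code.)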